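**Plan**

Positions are numbered as in carotenoids: ring C1–C6 (C1 = CMe2, C5 and C6 carry the hydroxyls), chain C7–C15, then C15′, C14′, C13′ and the ester carbon C12′.
Retrosynthesis: the C14–C15 single bond is cut first. C13 carries a methyl group cis to that bond, so the (13E)-C13(CH3)=C14 unit is the syn adduct of CH3–metal to a terminal alkyne C13≡C14–H. One flask therefore gives the methyl branch, the alkene geometry, the C14–metal bond (Cp2ZrCl2/Me3Al) and the bond to an (E,E)-C15 iododienoate (Pd(PPh3)4/ZnCl2).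
Further cuts: C11=C12 and C7=C8 (two Horner–Wadsworth–Emmons olefinations) lead back to a C10 ring aldehyde; the iododienoate comes from propargyl alcohol and a phosphorane.
Forward: β-cyclocitral → allylic alcohol → epoxide → trans-diol → aldehyde → C15 ester → C15 aldehyde → C18 trienyne → silyl protection → key coupling → desilylation. The six-membered ring is bought, and no ring is formed.
Stereochemistry: C5 and C6 come from Sharpless epoxidation of the ring C5=C6 alkene (L-(+)-diethyl tartrate) followed by invertive hydrolysis at C5, which gives the trans-(5R,6R)-diol. All alkenes are E through the olefinations, the syn carbometalation and stereoretentive couplings.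

Key step: step 14

Assumption: phosphonate 6 is drawn as its E isomer; the commercial reagent is an E/Z mixture whose anion equilibrates before it reacts.

**Route**

Step 1
Reactants: 1 β-cyclocitral (2,6,6-trimethylcyclohex-1-ene-1-carbaldehyde)
Product: 2 β-cyclogeraniol [(2,6,6-trimethylcyclohex-1-en-1-yl)methanol]
Conditions: NaBH4 (1 equiv), MeOH, 0 °C
Reagents that add atoms: none
Why: Borohydride 1,2-reduction of the hindered conjugated aldehyde should give the primary allylic alcohol that later directs the epoxidation; no stereocentre is formed.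

Step 2
Reactants: 2 β-cyclogeraniol
Product: 3 [(1S,6S)-2,2,6-trimethyl-7-oxabicyclo[4.1.0]heptan-1-yl]methanol
Conditions: Ti(OiPr)4 (10 mol %), L-(+)-diethyl tartrate (12 mol %), t-BuOOH (2 equiv), 4 Å molecular sieves, CH2Cl2, −20 °C
Reagents that add atoms: tert-butyl hydroperoxide, CC(C)(C)OO
Why: Sharpless asymmetric epoxidation: the allylic alkoxide bound to the Ti(OiPr)4/tartrate catalyst should receive the peroxide oxygen on the same alkene face as geraniol does with the L-(+)-ester (which gives the 2S,3S epoxide), so the C5 and C6 stereocentres are both set here as the (1S,6S)-epoxide by reagent control.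

Step 3
Reactants: 3 [(1S,6S)-2,2,6-trimethyl-7-oxabicyclo[4.1.0]heptan-1-yl]methanol
Product: 4 (1S,2R)-1-(hydroxymethyl)-2,6,6-trimethylcyclohexane-1,2-diol
Conditions: HClO4 (5 mol %), THF/H2O (3:1), 0 °C → rt
Reagents that add atoms: water, O
Why: Acid-catalysed anti opening of the epoxide by water (epoxide hydrolysis) should occur at C5, the tertiary carbon that is neither neopentylic nor next to the electron-withdrawing CH2OH group, with inversion at C5 and retention at C6, which turns the cis-epoxide into the trans-5,6-diol with the configuration of the target.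

Step 4
Reactants: 4 (1S,2R)-1-(hydroxymethyl)-2,6,6-trimethylcyclohexane-1,2-diol
Product: 5 (1R,2R)-1,2-dihydroxy-2,6,6-trimethylcyclohexane-1-carbaldehyde
Conditions: SO3·pyridine (3 equiv), DMSO, Et3N (5 equiv), CH2Cl2, 0 °C; used crude at once
Reagents that add atoms: none
Why: Parikh–Doering oxidation can only touch the primary alcohol, since both other hydroxyls are tertiary, and the new aldehyde has a quaternary α-carbon that cannot epimerise under the mild basic conditions at 0 °C.

Step 5
Reactants: 5 (1R,2R)-1,2-dihydroxy-2,6,6-trimethylcyclohexane-1-carbaldehyde; 6 triethyl 3-methyl-4-phosphonocrotonate [ethyl (2E)-4-(diethoxyphosphoryl)-3-methylbut-2-enoate]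
Product: 7 ethyl (2E,4E)-5-[(1R,2R)-1,2-dihydroxy-2,6,6-trimethylcyclohexyl]-3-methylpenta-2,4-dienoate
Conditions: 6 (2 equiv), n-BuLi (1.9 equiv), THF/DMPU, −78 °C; then 5, −78 → 0 °C
Reagents that add atoms: none
Why: Horner–Wadsworth–Emmons olefination with the vinylogous phosphonoacetate anion, which is too weakly basic to deprotonate the tertiary alcohols, should form the C7=C8 bond with E geometry under the usual thermodynamic control, while C9=C10 takes the E geometry favoured in the delocalised anion (a minor 9Z isomer would be removed by chromatography).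

Step 6
Reactants: 7 ethyl (2E,4E)-5-[(1R,2R)-1,2-dihydroxy-2,6,6-trimethylcyclohexyl]-3-methylpenta-2,4-dienoate
Product: 8 (1R,2R)-1-[(1E,3E)-5-hydroxy-3-methylpenta-1,3-dien-1-yl]-2,6,6-trimethylcyclohexane-1,2-diol
Conditions: i-Bu2AlH (5 equiv), CH2Cl2, −78 → 0 °C; aq KNaC4H4O6 work-up
Reagents that add atoms: none
Why: 1,2-Reduction of the dienoate with excess i-Bu2AlH (two equivalents are consumed by the hydroxyls) should give the allylic alcohol without touching the diene or the stereocentres.

Step 7
Reactants: 8 (1R,2R)-1-[(1E,3E)-5-hydroxy-3-methylpenta-1,3-dien-1-yl]-2,6,6-trimethylcyclohexane-1,2-diol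
Product: 9 (2E,4E)-5-[(1R,2R)-1,2-dihydroxy-2,6,6-trimethylcyclohexyl]-3-methylpenta-2,4-dienal
Conditions: MnO2 (20 equiv), CH2Cl2, rt
Reagents that add atoms: none
Why: Allylic oxidation with MnO2 is selective for the primary dienylic alcohol, because the tertiary C6 hydroxyl, although allylic, has no carbinol hydrogen.

Step 8
Reactants: 10 3-bromo-1-(trimethylsilyl)prop-1-yne
Product: 11 diethyl [3-(trimethylsilyl)prop-2-yn-1-yl]phosphonate
Conditions: P(OEt)3 (1.2 equiv), neat, 110 °C
Reagents that add atoms: triethyl phosphite, CCOP(OCC)OCC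
Why: Michaelis–Arbuzov reaction of the propargylic bromide with P(OEt)3, in which the silyl cap on the alkyne prevents isomerisation to an allenyl phosphonate.

Step 9
Reactants: 9 (2E,4E)-5-[(1R,2R)-1,2-dihydroxy-2,6,6-trimethylcyclohexyl]-3-methylpenta-2,4-dienal; 11 diethyl [3-(trimethylsilyl)prop-2-yn-1-yl]phosphonate
Product: 13 (1R,2R)-2,6,6-trimethyl-1-[(1E,3E,5E)-3-methylocta-1,3,5-trien-7-yn-1-yl]cyclohexane-1,2-diol, via C-silyl trienyne 12 (not isolated)
Conditions: 11 (3 equiv), LiN(SiMe3)2 (2.9 equiv), THF, −78 °C; 9, −78 → 0 °C; then MeOH, K2CO3 (0.5 equiv), rt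
Reagents that add atoms: none
Why: Horner–Wadsworth–Emmons olefination with the lithiated propargylic phosphonate should form the C11=C12 bond with E geometry, and methanolysis of the alkynyl C–Si bond with K2CO3 in the same flask frees the terminal alkyne C13≡C14–H.

Step 10
Reactants: 13 (1R,2R)-2,6,6-trimethyl-1-[(1E,3E,5E)-3-methylocta-1,3,5-trien-7-yn-1-yl]cyclohexane-1,2-diol
Product: 14 (1R,2R)-1-[(1E,3E,5E)-3-methylocta-1,3,5-trien-7-yn-1-yl]-2,6,6-trimethyl-1,2-bis(trimethylsilyloxy)cyclohexane
Conditions: 1-(trimethylsilyl)imidazole (6 equiv), CH2Cl2, rt → 40 °C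
Reagents that add atoms: 1-(trimethylsilyl)imidazole, C[Si](C)(C)n1ccnc1
Why: Silylation with 1-(trimethylsilyl)imidazole, a neutral and powerful silyl donor that reaches hindered tertiary alcohols without acid, should mask both hydroxyls before the organoaluminium step and leave the alkyne C–H untouched.

Step 11
Reactants: 15 propargyl alcohol (prop-2-yn-1-ol)
Product: 16 (2E)-3-(tributylstannyl)prop-2-en-1-ol
Conditions: Bu3SnH (1.1 equiv), AIBN (5 mol %), neat, 80 °C; chromatography
Reagents that add atoms: tributyltin hydride, CCCC[SnH](CCCC)CCCC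
Why: Radical hydrostannation: the stannyl radical adds to the terminal alkyne carbon and the reversible addition funnels the product to the E vinylstannane, which is separated from minor isomers by chromatography.

Step 12
Reactants: 16 (2E)-3-(tributylstannyl)prop-2-en-1-ol
Product: 17 (2E)-3-iodoprop-2-en-1-ol
Conditions: I2 (1.05 equiv), CH2Cl2, 0 °C
Reagents that add atoms: iodine, II
Why: Iododestannylation is an ipso electrophilic substitution at the vinyl carbon that proceeds with retention of the E geometry.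

Step 13
Reactants: 17 (2E)-3-iodoprop-2-en-1-ol; 18 methyl 2-(triphenylphosphoranylidene)propanoate
Product: 20 methyl (2E,4E)-5-iodo-2-methylpenta-2,4-dienoate, via (E)-3-iodoprop-2-enal 19 (not isolated)
Conditions: MnO2 (15 equiv), 18 (1.3 equiv), CH2Cl2, rt, dark
Reagents that add atoms: none
Why: Tandem MnO2 oxidation and Wittig olefination: the unstable (E)-3-iodoacrolein is trapped as it forms by the stabilised α-methyl ylide, which should give the (2E)-trisubstituted alkene while the iodoalkene keeps its geometry.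

Step 14
Reactants: 14 (1R,2R)-1-[(1E,3E,5E)-3-methylocta-1,3,5-trien-7-yn-1-yl]-2,6,6-trimethyl-1,2-bis(trimethylsilyloxy)cyclohexane; 20 methyl (2E,4E)-5-iodo-2-methylpenta-2,4-dienoate
Product: 23 methyl (2E,4E,6E,8E,10E,12E)-2,7,11-trimethyl-13-[(1R,2R)-2,6,6-trimethyl-1,2-bis(trimethylsilyloxy)cyclohexyl]trideca-2,4,6,8,10,12-hexaenoate, via alkenyldimethylalane 21 (not isolated), via alkenylzinc chloride 22 (not isolated)
Conditions: (i) Me3Al (3 equiv), Cp2ZrCl2 (0.3 equiv), ClCH2CH2Cl, 0 °C → rt; (ii) volatiles removed in vacuo, THF, ZnCl2 (1.1 equiv), 20 (1.0 equiv), Pd(PPh3)4 (5 mol %), rt, dark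
Reagents that add atoms: trimethylaluminium, C[Al](C)C
Why: Cp2ZrCl2 and Me3Al form a methylzirconium species that adds CH3 and metal syn across the terminal C13≡C14 triple bond of 14, with CH3 on the internal carbon C13, and exchange to aluminium gives the (13E)-alkenylalane 21; ZnCl2 then moves the alkenyl group to zinc (22), zerovalent palladium inserts into the C15–I bond of 20, and transmetalation followed by reductive elimination forms the C14–C15 bond with retention of both alkene geometries. The closest known reaction type is the tandem Negishi carboalumination/cross-coupling used to assemble retinoid and carotenoid polyenes from terminal enynes and ester-bearing alkenyl halides. No ring is closed and no stereocentre is formed; the C5 and C6 centres are spectators, and the one new stereochemical element, the E geometry of C13=C14, is controlled by the syn stereospecificity of the carbometalation. The step needs regioselectivity (metal on the unsubstituted terminus C14), chemoselectivity (the alkyne in preference to the di- and trisubstituted alkenes) and retention of geometry in the coupling; the terminal position of the alkyne at the end of the conjugated chain secures the first two, and the mild Pd(PPh3)4/ZnCl2 coupling at room temperature the third. The silyl ethers keep the tertiary hydroxyls from consuming Me3Al, and removing excess Me3Al before the coupling avoids methyl transfer to palladium and attack on the ester of 20.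

Step 15
Reactants: 23 methyl (2E,4E,6E,8E,10E,12E)-2,7,11-trimethyl-13-[(1R,2R)-2,6,6-trimethyl-1,2-bis(trimethylsilyloxy)cyclohexyl]trideca-2,4,6,8,10,12-hexaenoate
Product: 24 methyl (2E,4E,6E,8E,10E,12E)-13-[(1R,2R)-1,2-dihydroxy-2,6,6-trimethylcyclohexyl]-2,7,11-trimethyltrideca-2,4,6,8,10,12-hexaenoate
Conditions: Bu4NF (2.5 equiv), AcOH (2.5 equiv), THF, 0 °C, dark
Reagents that add atoms: none
Why: Fluoride-induced cleavage of the two Si–O bonds, buffered with acetic acid so that neither the methyl ester and hexaene nor the acid-sensitive allylic tertiary alcohol is harmed, should release the target without touching the stereocentres.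

**Compound list**

1 | β-cyclocitral (2,6,6-trimethylcyclohex-1-ene-1-carbaldehyde) | O=CC1=C(C)CCCC1(C)C | starting material
2 | β-cyclogeraniol [(2,6,6-trimethylcyclohex-1-en-1-yl)methanol] | OCC1=C(C)CCCC1(C)C | intermediate
3 | [(1S,6S)-2,2,6-trimethyl-7-oxabicyclo[4.1.0]heptan-1-yl]methanol | OC[C@]12O[C@@]1(C)CCCC2(C)C | intermediate
4 | (1S,2R)-1-(hydroxymethyl)-2,6,6-trimethylcyclohexane-1,2-diol | OC[C@@]1(O)C(C)(C)CCC[C@@]1(C)O | intermediate
5 | (1R,2R)-1,2-dihydroxy-2,6,6-trimethylcyclohexane-1-carbaldehyde | O=C[C@@]1(O)C(C)(C)CCC[C@@]1(C)O | intermediate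
6 | triethyl 3-methyl-4-phosphonocrotonate [ethyl (2E)-4-(diethoxyphosphoryl)-3-methylbut-2-enoate] | CCOC(=O)/C=C(C)/CP(=O)(OCC)OCC | starting material
7 | ethyl (2E,4E)-5-[(1R,2R)-1,2-dihydroxy-2,6,6-trimethylcyclohexyl]-3-methylpenta-2,4-dienoate | CCOC(=O)/C=C(C)/C=C/[C@@]1(O)C(C)(C)CCC[C@@]1(C)O | intermediate
8 | (1R,2R)-1-[(1E,3E)-5-hydroxy-3-methylpenta-1,3-dien-1-yl]-2,6,6-trimethylcyclohexane-1,2-diol | OC/C=C(C)/C=C/[C@@]1(O)C(C)(C)CCC[C@@]1(C)O | intermediate
9 | (2E,4E)-5-[(1R,2R)-1,2-dihydroxy-2,6,6-trimethylcyclohexyl]-3-methylpenta-2,4-dienal | O=C/C=C(C)/C=C/[C@@]1(O)C(C)(C)CCC[C@@]1(C)O | intermediate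
10 | 3-bromo-1-(trimethylsilyl)prop-1-yne | C[Si](C)(C)C#CCBr | starting material
11 | diethyl [3-(trimethylsilyl)prop-2-yn-1-yl]phosphonate | CCOP(=O)(CC#C[Si](C)(C)C)OCC | intermediate
12 | (1R,2R)-2,6,6-trimethyl-1-[(1E,3E,5E)-3-methyl-8-(trimethylsilyl)octa-1,3,5-trien-7-yn-1-yl]cyclohexane-1,2-diol (C-silyl trienyne) | C[Si](C)(C)C#C/C=C/C=C(C)/C=C/[C@@]1(O)C(C)(C)CCC[C@@]1(C)O | intermediate
13 | (1R,2R)-2,6,6-trimethyl-1-[(1E,3E,5E)-3-methylocta-1,3,5-trien-7-yn-1-yl]cyclohexane-1,2-diol | C#C/C=C/C=C(C)/C=C/[C@@]1(O)C(C)(C)CCC[C@@]1(C)O | intermediate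
14 | (1R,2R)-1-[(1E,3E,5E)-3-methylocta-1,3,5-trien-7-yn-1-yl]-2,6,6-trimethyl-1,2-bis(trimethylsilyloxy)cyclohexane | C#C/C=C/C=C(C)/C=C/[C@@]1(O[Si](C)(C)C)C(C)(C)CCC[C@@]1(C)O[Si](C)(C)C | intermediate
15 | propargyl alcohol (prop-2-yn-1-ol) | C#CCO | starting material
16 | (2E)-3-(tributylstannyl)prop-2-en-1-ol | OC/C=C/[Sn](CCCC)(CCCC)CCCC | intermediate
17 | (2E)-3-iodoprop-2-en-1-ol | OC/C=C/I | intermediate
18 | methyl 2-(triphenylphosphoranylidene)propanoate | COC(=O)C(C)=P(c1ccccc1)(c1ccccc1)c1ccccc1 | starting material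
19 | (E)-3-iodoprop-2-enal | O=C/C=C/I | intermediate
20 | methyl (2E,4E)-5-iodo-2-methylpenta-2,4-dienoate | COC(=O)/C(C)=C/C=C/I | intermediate
21 | dimethyl{(1E,3E,5E,7E)-2,6-dimethyl-8-[(1R,2R)-2,6,6-trimethyl-1,2-bis(trimethylsilyloxy)cyclohexyl]octa-1,3,5,7-tetraen-1-yl}alumane (alkenyldimethylalane) | C[Al](C)/C=C(C)/C=C/C=C(C)/C=C/[C@@]1(O[Si](C)(C)C)C(C)(C)CCC[C@@]1(C)O[Si](C)(C)C | intermediate
22 | chloro{(1E,3E,5E,7E)-2,6-dimethyl-8-[(1R,2R)-2,6,6-trimethyl-1,2-bis(trimethylsilyloxy)cyclohexyl]octa-1,3,5,7-tetraen-1-yl}zinc (alkenylzinc chloride) | Cl[Zn]/C=C(C)/C=C/C=C(C)/C=C/[C@@]1(O[Si](C)(C)C)C(C)(C)CCC[C@@]1(C)O[Si](C)(C)C | intermediate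
23 | methyl (2E,4E,6E,8E,10E,12E)-2,7,11-trimethyl-13-[(1R,2R)-2,6,6-trimethyl-1,2-bis(trimethylsilyloxy)cyclohexyl]trideca-2,4,6,8,10,12-hexaenoate | COC(=O)/C(C)=C/C=C/C=C(C)/C=C/C=C(C)/C=C/[C@@]1(O[Si](C)(C)C)C(C)(C)CCC[C@@]1(C)O[Si](C)(C)C | intermediate
24 | methyl (2E,4E,6E,8E,10E,12E)-13-[(1R,2R)-1,2-dihydroxy-2,6,6-trimethylcyclohexyl]-2,7,11-trimethyltrideca-2,4,6,8,10,12-hexaenoate | COC(=O)/C(C)=C/C=C/C=C(C)/C=C/C=C(C)/C=C/[C@@]1(O)C(C)(C)CCC[C@@]1(C)O | target

**Summary**

Total step count: 15.
Longest linear sequence: 11 steps (steps 1–7, 9, 10, 14, 15).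

Steps most likely to fail:

1. Step 14. The Lewis-acidic Me3Al/Cp2ZrCl2 medium may ionise the tertiary, polyene-conjugated C6–O bond or strip the silyl groups. Metalation of the alkyne C–H may compete with carbometalation, and the polyenyl metal may lose geometric purity before it couples. The fallback sets out from 14 and avoids Lewis acids. CuCl-catalysed formal methylboration (CuCl, Xantphos, NaOtBu, B2pin2, MeI, THF, rt) should add boron to C14 and methyl to C13 in a syn fashion under basic conditions. This gives 2-{(1E,3E,5E,7E)-2,6-dimethyl-8-[(1R,2R)-2,6,6-trimethyl-1,2-bis(trimethylsilyloxy)cyclohexyl]octa-1,3,5,7-tetraen-1-yl}-4,4,5,5-tetramethyl-1,3,2-dioxaborolane F1. Suzuki–Miyaura coupling of this boronate with 20 (Pd(PPh3)4, aq K3PO4, THF, rt) forms the same C14–C15 bond and comes back to the route at 23.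

2. Step 5. Under the basic conditions the α,β-dihydroxy aldehyde may undergo α-ketol ring expansion or retro-aldol ring cleavage. Addition to the hindered carbonyl may be slow, and the C9=C10 geometry may erode. The fallback sets out from 4 and removes the free hydroxyls before the aldehyde is made. Persilylation (Me3SiCl, imidazole, DMF) gives (1S,2R)-2,6,6-trimethyl-1,2-bis(trimethylsilyloxy)-1-[(trimethylsilyloxy)methyl]cyclohexane F2. Swern oxidation (oxalyl chloride, DMSO, −78 °C, then Et3N) converts a primary trimethylsilyl ether directly into the aldehyde while tertiary silyl ethers persist, and should give (1R,2R)-2,6,6-trimethyl-1,2-bis(trimethylsilyloxy)cyclohexane-1-carbaldehyde F3. Olefination with the anion of 6 as in step 5 gives ethyl (2E,4E)-3-methyl-5-[(1R,2R)-2,6,6-trimethyl-1,2-bis(trimethylsilyloxy)cyclohexyl]penta-2,4-dienoate F4. Desilylation (Bu4NF, AcOH, THF) comes back to the route at 7.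

3. Step 3. Water may attack partly at C6, which would give the enantiomeric trans-diol and lower the optical purity, and the acid may cause semipinacol ring contraction of the epoxide. The fallback sets out from 3 and replaces free acid by chelation-directed delivery of a carboxylate. Ti(OiPr)4 (1.5 equiv) and PhCO2H in CH2Cl2 at rt bind the epoxy alkoxide to titanium and open the epoxide at the distal carbon C5 with inversion. This gives (1R,2S)-2-hydroxy-2-(hydroxymethyl)-1,3,3-trimethylcyclohexyl benzoate F5. Methanolysis of the ester (K2CO3, MeOH) comes back to the route at 4.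

**Further compounds**

F1 | step 14 | 2-{(1E,3E,5E,7E)-2,6-dimethyl-8-[(1R,2R)-2,6,6-trimethyl-1,2-bis(trimethylsilyloxy)cyclohexyl]octa-1,3,5,7-tetraen-1-yl}-4,4,5,5-tetramethyl-1,3,2-dioxaborolane | CC1(C)OB(/C=C(C)/C=C/C=C(C)/C=C/[C@@]2(O[Si](C)(C)C)C(C)(C)CCC[C@@]2(C)O[Si](C)(C)C)OC1(C)C
F2 | step 5 | (1S,2R)-2,6,6-trimethyl-1,2-bis(trimethylsilyloxy)-1-[(trimethylsilyloxy)methyl]cyclohexane | C[Si](C)(C)OC[C@@]1(O[Si](C)(C)C)C(C)(C)CCC[C@@]1(C)O[Si](C)(C)C
F3 | step 5 | (1R,2R)-2,6,6-trimethyl-1,2-bis(trimethylsilyloxy)cyclohexane-1-carbaldehyde | O=C[C@@]1(O[Si](C)(C)C)C(C)(C)CCC[C@@]1(C)O[Si](C)(C)C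
F4 | step 5 | ethyl (2E,4E)-3-methyl-5-[(1R,2R)-2,6,6-trimethyl-1,2-bis(trimethylsilyloxy)cyclohexyl]penta-2,4-dienoate | CCOC(=O)/C=C(C)/C=C/[C@@]1(O[Si](C)(C)C)C(C)(C)CCC[C@@]1(C)O[Si](C)(C)C
F5 | step 3 | (1R,2S)-2-hydroxy-2-(hydroxymethyl)-1,3,3-trimethylcyclohexyl benzoate | OC[C@@]1(O)C(C)(C)CCC[C@@]1(C)OC(=O)c1ccccc1
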